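Free catalyst is the concentration to follow here.

| flask | starting material | free catalyst | remark | time |
|---|---|---|---|---|
| Friday's | 0.80 M | 5.5 mM | run made earlier |  |
| Tuesday's | 1.1 M | 5.5 mM | run made earlier |  |
| Thursday's | 1.8 M | 5.5 mM | run made earlier |  |
| Monday's | 0.80 M | 8.2 mM | run made earlier |  |
| midnight | 0.80 M (fed, over 1.50 d) | 5.5 mM | all but starting material at the start; starting material goes in evenly over 1.50 d, the run ends at 3.0 d | 3.0 d |
| dusk | 0.80 M | 5.5 mM | a single well-mixed tank run continuously and read at steady state, 3.0 d in it on average |  |
| autumn | 0.80 M | 5.5 mM | a closed flask charged with all of it at once and left for 3.0 d | 3.0 d |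

Friday's run (percent of the starting material charged)

| time / h | target / % | isomer of the product / % |
|---|---|---|
| 3.00 | 13 | 4 |
| 8.00 | 43 | 1 |
| 15.0 | 68 | 8 |
| 25.0 | 69 | 24 |
| 30.0 | 63 | 34 |
| 40.0 | 50 | 51 |

Tuesday's run (percent of the starting material charged)

| time / d | target / % | isomer of the product / % |
|---|---|---|
| 0.417 | 43 | 0 |
| 0.833 | 72 | 7 |
| 1.25 | 72 | 27 |
| 1.67 | 58 | 42 |
| 2.08 | 41 | 55 |
| 2.50 | 34 | 64 |

Thursday's run (percent of the starting material charged)

| time / d | target / % | isomer of the product / % |
|---|---|---|
| 0.208 | 15 | 0 |
| 0.333 | 23 | 0 |
| 0.500 | 38 | 1 |
| 0.833 | 53 | 0 |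
| 1.67 | 73 | 24 |
| 2.50 | 42 | 55 |

Monday's run (percent of the starting material charged)

| time / d | target / % | isomer of the product / % |
|---|---|---|
| 0.208 | 40 | 1 |
| 0.625 | 76 | 16 |
| 1.04 | 50 | 44 |
| 1.67 | 32 | 68 |
| 2.50 | 25 | 79 |

(standard deviation of a reading: 2 percentage points)

- the stated concentrations are those of everything mixed, before any reaction; amounts are the same in each set-up
- the feed brings no volume worth counting
- the earlier runs were made in a closed, stirred flask

* order of the set-ups by the share of target in all that became target or isomer of the product, at the outlet or at the end, highest first (midnight / dusk / autumn)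
* share of target in all that became target or isomer of the product, at the outlet or at the end, midnight
* share of target in all that became target or isomer of the product, at the outlet or at the end, dusk
* share of target in all that became target or isomer of the product, at the outlet or at the end, autumn

Autumn has Friday's charge, but Friday's readings stop at 40.0 h, sooner than 3.0 d. Autumn's end stands at 3.00 d on the catalyst clock, the elapsed time multiplied by the free catalyst charged over Friday's 5.5 mM. The working rule, for closed isothermal flasks with equal loadings, is that equal clock readings hold nearly equal contents. Monday's reading at 0.208 d stands at 7.44 h on this clock and shows 40% target. Friday's at 8.00 h shows 43%, and the scatter is 2 percentage points.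

1. First instants. By 8.00 h Friday's flask reads far more target than isomer of the product, 43% against 1%: kinetic control.

2. Middle. At 15.0 h Friday's flask reads 68% target and 8% isomer, so 24.0% of the charge is still unaccounted for. Isomer is starting to matter.

3. Late. At 40.0 h Friday's two products read 50% and 51%, which is the whole charge within scatter. Since 25.0 h Friday's target has read lower and its isomer higher, a drift towards thermodynamic control.

4. End. Monday's flask runs past autumn's mark: its share of target is 32.0% at clock 2.49 d and 24.0% at clock 3.73 d. A straight line between them gives my own 28.7% for autumn.

Midnight's charge stays 2.25 d on average, less than autumn's, so it should keep more target.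

The forecast ranks dusk > midnight > autumn, with 44% for dusk, 36% for midnight and 29% for autumn. Of dusk it says “the mixed-tank residence distribution leaves more target”.

The set-ups give dusk > midnight > autumn: dusk 41.8%, midnight 33.0%, autumn 26.4%.

    starting material + free catalyst → catalyst intermediate (k = 57.0 M⁻¹ h⁻¹)
    catalyst intermediate → free catalyst + target (k = 11.0 h⁻¹)
    target + free catalyst ⇌ isomer of the product + free catalyst, rate k3*[free catalyst]*[target] forward; the back reaction follows from the equilibrium constant (K = 4.60, k = 6.10 M⁻¹ h⁻¹)

Autumn's 26.4% is lower than 32.0% and higher than 24.0%, inside Monday's bracket. A neighbouring flask has autumn's charge and time with 2.20 mM of free catalyst, so it stands at 28.8 h on the clock. That lies between Friday's readings at 25.0 h and 30.0 h, whose shares were 74.2% and 64.9%. The neighbour gives 67.3%, with more target than isomer of the product: 66.8% against 32.4%.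

Readings and results were generated by integration for an exercise; the scatter is artificial.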